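C1 is the ester carbon, C2 the methine, C3–C6 the carbons of the dioxane (ring B), C7–C8 the linker and C9–C14 the enone ring A (C11 carbonyl). R = 2-(2,6,6-trimethyl-3-oxocyclohex-1-en-1-yl)ethyl, that is C7–C14.
Enabling feature: on ring B the side chain at C3 and the methyl group at C6 lie on one face. The two carbons attached there can therefore be tied together as the neighbouring CHOH carbons of a cyclohexa-3,5-diene-cis-1,2-diol in which C3 and C6 are the diene termini.
Cuts, in retrosynthetic order: C2 with its methyl group (Wolff homologation), the bond between the two appendage carbons (glycol cleavage read backwards), O–C3 and O–C6 together ([4+2] with singlet oxygen), C6–C7 (B-alkyl Suzuki–Miyaura), C8–C9 (Stork–Danheiser vinylation).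
Forward: ring A is bought as a dione and dressed, and the carbocycle holding C3–C6 comes from enzymatic dearomatisation of 1-bromo-4-iodobenzene. The two are joined at C6–C7, ring B closes in the cycloaddition, and the helper carbocycle is then cut open so that its two carbons become the 6-methyl group and C1.
Stereochemistry: the dioxygenase sets two carbinol centres, and their acetonide sends oxygen to the other face, which fixes C3 (S) and C6 (R). Glycol cleavage deletes the carbinol centres, C3 migrates with retention in the Wolff step, and C2 (R) comes from substrate-controlled protonation of the ketene–methanol adduct.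

Key step: step 9

Assumption: the size difference between iodine and bromine is taken to be large enough for the dioxygenase to oxidise mainly next to iodine; enantiomeric purity is to be measured at the bromodiol stage before material is carried on.

Step 1
Reactants: 1 1-bromo-4-iodobenzene
Product: 2 (1S,2R)-3-bromo-6-iodocyclohexa-3,5-diene-1,2-diol
Conditions: E. coli JM109(pDTG601) whole cells (toluene dioxygenase), IPTG, glucose, air, phosphate buffer pH 7, 35 °C
Reagents that add atoms: dioxygen, O=O
Why: Enzymatic arene cis-dihydroxylation (dearomatisation) puts both oxygen atoms on one face of the ring bond next to the larger halogen, so iodine occupies the site that the lone substituent of a monosubstituted benzene normally takes and the enzyme pocket sets both carbinol centres.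

Step 2
Reactants: 2 (1S,2R)-3-bromo-6-iodocyclohexa-3,5-diene-1,2-diol
Product: 3 (1R,2R)-3-bromocyclohexa-3,5-diene-1,2-diol
Conditions: Bu3SnH (1.05 equiv), Et3B (cat.), air, THF, 0 °C to rt
Reagents that add atoms: none
Why: Radical hydrodehalogenation is chemoselective because the stannyl radical abstracts iodine from an alkenyl C–I bond far faster than bromine from C–Br, which leaves both carbinol centres untouched and the bromine on the diene terminus that will become C6, the enantiomeric series opposite to the diol of bromobenzene itself.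

Step 3
Reactants: 3 (1R,2R)-3-bromocyclohexa-3,5-diene-1,2-diol; 4 2,2-dimethoxypropane
Product: 5 (3aR,7aR)-4-bromo-2,2-dimethyl-3a,7a-dihydro-1,3-benzodioxole
Conditions: TsOH·H2O (cat.), CH2Cl2, 0 °C to rt; kept cold and used promptly
Reagents that add atoms: none
Why: Acid-catalysed transketalisation with loss of methanol closes a dioxolane on the cis-diol, blocks dehydration to a phenol and installs the group that will later shield one face of the diene.

Step 4
Reactants: 6 4,4-dimethylcyclohexane-1,3-dione
Product: 7 2,4,4-trimethylcyclohexane-1,3-dione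
Conditions: MeI, NaOH, H2O–dioxane, reflux
Reagents that add atoms: iodomethane, CI
Why: C-alkylation of the stabilised 1,3-dicarbonyl enolate places the future C10 methyl group between the two carbonyls, the standard entry to 2-alkylcyclohexane-1,3-diones.

Step 5
Reactants: 7 2,4,4-trimethylcyclohexane-1,3-dione
Product: 8 3-isobutoxy-2,6,6-trimethylcyclohex-2-en-1-one
Conditions: i-BuOH, TsOH·H2O (cat.), toluene, reflux, Dean–Stark
Reagents that add atoms: isobutanol, CC(C)CO
Why: Acid-catalysed enol etherification with removal of water takes place at the carbonyl remote from the gem-dimethyl group, because the alcohol adds to the less hindered carbonyl, so the carbonyl next to the quaternary carbon stays free for the next addition.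

Step 6
Reactants: 8 3-isobutoxy-2,6,6-trimethylcyclohex-2-en-1-one; 9 vinylmagnesium bromide
Product: 11 2,4,4-trimethyl-3-vinylcyclohex-2-en-1-one, via tertiary carbinol 10 (not isolated)
Conditions: THF, 0 °C to rt; then 1 M HCl, rt
Reagents that add atoms: none
Why: In this Stork–Danheiser sequence the Grignard reagent adds 1,2 to the only free carbonyl, which has no hydrogen on its quaternary flank to be enolised, and acid hydrolysis of 10 with allylic transposition unveils the enone with the vinyl group on C9 beside the gem-dimethyl carbon (C8–C9 bond).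

Step 7
Reactants: 11 2,4,4-trimethyl-3-vinylcyclohex-2-en-1-one; 5 (3aR,7aR)-4-bromo-2,2-dimethyl-3a,7a-dihydro-1,3-benzodioxole
Product: 13 (3aS,7aR)-4-[2-(3-hydroxy-2,6,6-trimethylcyclohex-1-en-1-yl)ethyl]-2,2-dimethyl-3a,7a-dihydro-1,3-benzodioxole (both C11 epimers), via bis-boron adduct 12 (not isolated)
Conditions: 9-BBN-H (2.2 equiv per 11), THF, 0 °C to rt; then 5, PdCl2(dppf) (5 mol %), Cs2CO3, DMF–H2O, rt to 40 °C
Reagents that add atoms: 9-BBN-H, [H]B1C2CCCC1CCC2 (its boron units sit in 12 only, none of its atoms other than hydrogen reach 13)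
Why: 9-BBN reduces enones 1,2, hydroborates monosubstituted alkenes at the terminal carbon and ignores tetrasubstituted alkenes, so two equivalents replace an unreliable ketone-versus-alkene competition by the defined species 12, whose primary B-alkyl group alone transmetalates in the B-alkyl Suzuki–Miyaura coupling after oxidative addition of the alkenyl bromide to zerovalent palladium (C6–C7 bond), while the uncontrolled C11 carbinol centre is erased in step 8.

Step 8
Reactants: 13 (3aS,7aR)-4-[2-(3-hydroxy-2,6,6-trimethylcyclohex-1-en-1-yl)ethyl]-2,2-dimethyl-3a,7a-dihydro-1,3-benzodioxole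
Product: 14 (3aS,7aR)-2,2-dimethyl-4-R-3a,7a-dihydro-1,3-benzodioxole
Conditions: MnO2 (activated, excess), CH2Cl2, rt
Reagents that add atoms: none
Why: Allylic alcohol oxidation with MnO2 is neutral, is routine for 3-hydroxy-2,6,6-trimethylcyclohexenyl rings, leaves the acid-sensitive diene acetonide alone, merges the two C11 epimers and restores the enone that will protect C9=C10 from singlet oxygen.

Step 9
Reactants: 14 (3aS,7aR)-2,2-dimethyl-4-R-3a,7a-dihydro-1,3-benzodioxole
Product: 15 (1R,4S,7R,8S)-7,8-isopropylidenedioxy-1-R-2,3-dioxabicyclo[2.2.2]oct-5-ene (acetonide anti to the O–O bridge; C3 S, C6 R)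
Conditions: O2, tetraphenylporphyrin (cat.), visible light, CH2Cl2, −78 °C
Reagents that add atoms: dioxygen, O=O
Why: Energy transfer from photoexcited tetraphenylporphyrin gives singlet oxygen, which adds suprafacially and in concert across the termini C3 and C6 of the ring diene of 14, a hetero-Diels–Alder [4+2] cycloaddition of the kind long established for acetonides of microbial arene cis-dihydrodiols. Ring B closes by cycloaddition: the O–C3 and O–C6 bonds form together and the dioxane appears as the dihydrodioxine bridge of a 2,3-dioxabicyclo[2.2.2]octene. C3 (S) and C6 (R) are both fixed by the choice of diene face, and that choice is made by the enzyme-derived acetonide, whose dioxolane ring and inward methyl group cover their own side so that oxygen arrives anti to it. The two carbinol carbons therefore stay on C3 and C6 on the face away from the peroxide, which is the cis relation of the C3 side chain and the 6-methyl group. Besides facial selectivity the step needs chemoselectivity against ene reactions: the diene is locked s-cis and planar, so cycloaddition outruns hydrogen abstraction at C7, and C9=C10 is conjugated to the C11 carbonyl and too electron-poor to react, which is why 13 is oxidised first. Low temperature and the absence of base keep 15 from rearranging to a bis-epoxide or from Kornblum–DeLaMare opening at the C3–H.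

Step 10
Reactants: 15 (1R,4S,7R,8S)-7,8-isopropylidenedioxy-1-R-2,3-dioxabicyclo[2.2.2]oct-5-ene
Product: 16 (1R,4S,7R,8S)-7,8-isopropylidenedioxy-1-R-2,3-dioxabicyclo[2.2.2]octane
Conditions: KO2CN=NCO2K, AcOH, CH2Cl2–MeOH, −20 to 0 °C
Reagents that add atoms: none
Why: Diimide reduction transfers two hydrogens in concert to the strained, unpolarised C4=C5 bond without touching the O–O bond, the standard way to saturate bicyclic endoperoxides, while the tetrasubstituted conjugated C9=C10 bond is inert.

Step 11
Reactants: 16 (1R,4S,7R,8S)-7,8-isopropylidenedioxy-1-R-2,3-dioxabicyclo[2.2.2]octane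
Product: 17 (1R,4S,7R,8S)-1-R-2,3-dioxabicyclo[2.2.2]octane-7,8-diol
Conditions: CF3CO2H–H2O–THF, 0 °C to rt
Reagents that add atoms: none
Why: Acid-catalysed ketal hydrolysis frees the cis-diol, since dialkyl peroxide and enone tolerate aqueous acid, whereas base, which would trigger Kornblum–DeLaMare cleavage at the C3–H, is avoided.

Step 12
Reactants: 17 (1R,4S,7R,8S)-1-R-2,3-dioxabicyclo[2.2.2]octane-7,8-diol
Product: 19 (3S,6R)-3,6-bis(hydroxymethyl)-6-R-1,2-dioxane, via dialdehyde 18 (not isolated)
Conditions: NaIO4 on SiO2, CH2Cl2, 0 °C; filter; then EtOH, NaBH4, −78 °C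
Reagents that add atoms: none
Why: Malaprade glycol cleavage is fast for the eclipsed cis-diol of the rigid bicycle and leaves the two former carbinol carbons as formyl groups cis on C3 and C6, and immediate low-temperature borohydride reduction, which takes aldehydes ahead of the hindered conjugated ketone, removes the α-peroxy aldehyde before C3 can enolise.

Step 13
Reactants: 19 (3S,6R)-3,6-bis(hydroxymethyl)-6-R-1,2-dioxane
Product: 20 (3S,6R)-3-(tert-butyldimethylsilyloxymethyl)-6-hydroxymethyl-6-R-1,2-dioxane
Conditions: TBSCl (1.0 equiv), imidazole, CH2Cl2, −20 °C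
Reagents that add atoms: tert-butyldimethylsilyl chloride, CC(C)(C)[Si](C)(C)Cl
Why: Sterically governed monosilylation differentiates the two arms, because the CH2OH on the tertiary carbon C3 reacts much faster with the bulky chlorosilane than the neopentyl-type CH2OH on quaternary C6.

Step 14
Reactants: 20 (3S,6R)-3-(tert-butyldimethylsilyloxymethyl)-6-hydroxymethyl-6-R-1,2-dioxane
Product: 22 (3S,6R)-3-(tert-butyldimethylsilyloxymethyl)-6-iodomethyl-6-R-1,2-dioxane, via triflate 21 (not isolated)
Conditions: Tf2O, 2,6-lutidine, CH2Cl2, −78 °C; then Bu4NI, −78 °C to rt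
Reagents that add atoms: tetrabutylammonium iodide, CCCC[N+](CCCC)(CCCC)CCCC.[I-]; triflic anhydride, O=S(=O)(OS(=O)(=O)C(F)(F)F)C(F)(F)F (its CF3SO2 group sits in 21 only)
Why: SN2 displacement of a sulfonate works here because a triflate is reactive enough for a neopentyl-type carbon flanked by an oxygenated quaternary centre, as with hindered primary carbohydrate triflates, and the sequence avoids phosphine reagents that would deoxygenate the peroxide.

Step 15
Reactants: 22 (3S,6R)-3-(tert-butyldimethylsilyloxymethyl)-6-iodomethyl-6-R-1,2-dioxane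
Product: 23 (3S,6R)-3-(tert-butyldimethylsilyloxymethyl)-6-methyl-6-R-1,2-dioxane
Conditions: Bu3SnH (1.5 equiv, about 1 M), Et3B (cat.), air, toluene, −20 °C
Reagents that add atoms: none
Why: In this radical chain hydrodeiodination iodine abstraction by the stannyl radical is far faster than its attack on O–O, and concentrated tin hydride at low temperature should trap the β-peroxyalkyl radical before it closes onto oxygen, as in tin hydride reductions of β-halo dialkyl peroxides, while C6 is not involved and keeps its configuration.

Step 16
Reactants: 23 (3S,6R)-3-(tert-butyldimethylsilyloxymethyl)-6-methyl-6-R-1,2-dioxane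
Product: 26 (3S,6R)-6-methyl-6-R-1,2-dioxane-3-carboxylic acid, via primary alcohol 24 (not isolated), via aldehyde 25 (not isolated)
Conditions: CrO3, H2SO4, H2O, acetone, 0 °C; acidic extractive work-up
Reagents that add atoms: water, O
Why: In the Jones oxidation the aqueous acid strips the primary silyl ether and hexavalent chromium carries alcohol 24 through the hydrate of aldehyde 25 to the acid in one operation, dialkyl peroxide and enone being inert to it, and the acidic medium and work-up spare the C3–H and avoid the carboxylate.

Step 17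
Reactants: 26 (3S,6R)-6-methyl-6-R-1,2-dioxane-3-carboxylic acid; 27 N-ethyl-N-nitrosourea
Product: 30 2-diazo-1-[(3S,6R)-6-methyl-6-R-1,2-dioxan-3-yl]propan-1-one, via acid chloride 28 (not isolated), via diazoethane 29 (not isolated)
Conditions: Me2C=C(Cl)NMe2, CH2Cl2, 0 °C; then added to excess CH3CHN2 in Et2O (from 27, 50% aq KOH, Et2O, 0 °C), −20 to 0 °C
Reagents that add atoms: 1-chloro-N,N,2-trimethylprop-1-en-1-amine, CC(C)=C(Cl)N(C)C (its chlorine sits in 28 only)
Why: Neutral acid chloride formation with the α-chloroenamine followed by acylation of diazoethane (first half of an Arndt–Eistert homologation, a second equivalent of diazoethane taking up HCl) never generates the carboxylate, which would be aligned for decarboxylative Grob-type cleavage of the O–O bond, nor a base able to enolise C3, so C3 stays S.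

Step 18
Reactants: 30 2-diazo-1-[(3S,6R)-6-methyl-6-R-1,2-dioxan-3-yl]propan-1-one
Product: 33 methyl diacarnoate A (2R,3S,6R), via methylketene 31 (not isolated), via ketene hemiacetal 32 (not isolated)
Conditions: hν (365 nm LED), MeOH–CH2Cl2, −78 °C
Reagents that add atoms: methanol, CO
Why: The photochemical Wolff rearrangement (second half of the Arndt–Eistert sequence) shifts C3 to the diazo carbon with retention to give methylketene 31, methanol adds in the ketene plane from the methyl side to give hemiacetal 32, and in 32 A1,3 strain turns H-3 toward the cis hydroxyl while the C3–O bond stands perpendicular to the electron-rich double bond, so that proton transfer to C2 anti to that C–O bond, the sense known for protonation of β-alkoxy ester enolates and for anti addition of alcohols to (E)-2-methylenoates, should set C2 as R, low temperature sharpening the choice as in related diazoethane homologations of α-heteroatom acids.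

Compound list
1 | 1-bromo-4-iodobenzene | Brc1ccc(I)cc1 | starting material
2 | (1S,2R)-3-bromo-6-iodocyclohexa-3,5-diene-1,2-diol (cis-diol, carbinol next to C–I is S) | O[C@@H]1C(I)=CC=C(Br)[C@@H]1O | intermediate
3 | (1R,2R)-3-bromocyclohexa-3,5-diene-1,2-diol (cis-diol) | O[C@@H]1C=CC=C(Br)[C@@H]1O | intermediate
4 | 2,2-dimethoxypropane | COC(C)(C)OC | starting material
5 | (3aR,7aR)-4-bromo-2,2-dimethyl-3a,7a-dihydro-1,3-benzodioxole | CC1(C)O[C@@H]2C=CC=C(Br)[C@@H]2O1 | intermediate
6 | 4,4-dimethylcyclohexane-1,3-dione | CC1(C)CCC(=O)CC1=O | starting material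
7 | 2,4,4-trimethylcyclohexane-1,3-dione | CC1C(=O)CCC(C)(C)C1=O | intermediate
8 | 3-isobutoxy-2,6,6-trimethylcyclohex-2-en-1-one | CC(C)COC1=C(C)C(=O)C(C)(C)CC1 | intermediate
9 | vinylmagnesium bromide | C=C[Mg]Br | starting material
10 | 3-isobutoxy-2,6,6-trimethyl-1-vinylcyclohex-2-en-1-ol (racemic, not isolated) | CC(C)COC1=C(C)C(O)(C=C)C(C)(C)CC1 | intermediate
11 | 2,4,4-trimethyl-3-vinylcyclohex-2-en-1-one | C=CC1=C(C)C(=O)CCC1(C)C | intermediate
12 | bis-boron adduct: C7 bound to 9-BBN, C11 oxygen bound to a second 9-BBN (racemic at C11, not isolated) | CC1=C(CCB2C3CCCC2CCC3)C(C)(C)CCC1OB1C2CCCC1CCC2 | intermediate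
13 | (3aS,7aR)-4-[2-(3-hydroxy-2,6,6-trimethylcyclohex-1-en-1-yl)ethyl]-2,2-dimethyl-3a,7a-dihydro-1,3-benzodioxole (both C11 epimers) | CC1(C)O[C@@H]2C=CC=C(CCC3=C(C)C(O)CCC3(C)C)[C@@H]2O1 | intermediate
14 | 3-{2-[(3aS,7aR)-2,2-dimethyl-3a,7a-dihydro-1,3-benzodioxol-4-yl]ethyl}-2,4,4-trimethylcyclohex-2-en-1-one (key-step precursor) | CC1(C)O[C@@H]2C=CC=C(CCC3=C(C)C(=O)CCC3(C)C)[C@@H]2O1 | intermediate
15 | (1R,4S,7R,8S)-7,8-isopropylidenedioxy-1-R-2,3-dioxabicyclo[2.2.2]oct-5-ene, acetonide anti to O–O (key-step product) | CC1(C)O[C@@H]2[C@@H]3C=C[C@@](CCC4=C(C)C(=O)CCC4(C)C)(OO3)[C@@H]2O1 | intermediate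
16 | (1R,4S,7R,8S)-7,8-isopropylidenedioxy-1-R-2,3-dioxabicyclo[2.2.2]octane | CC1(C)O[C@@H]2[C@@H]3CC[C@@](CCC4=C(C)C(=O)CCC4(C)C)(OO3)[C@@H]2O1 | intermediate
17 | (1R,4S,7R,8S)-1-R-2,3-dioxabicyclo[2.2.2]octane-7,8-diol | O[C@@H]1[C@@H]2CC[C@@](CCC3=C(C)C(=O)CCC3(C)C)(OO2)[C@@H]1O | intermediate
18 | (3S,6R)-6-R-1,2-dioxane-3,6-dicarbaldehyde (not isolated) | O=C[C@@H]1CC[C@@](C=O)(CCC2=C(C)C(=O)CCC2(C)C)OO1 | intermediate
19 | (3S,6R)-3,6-bis(hydroxymethyl)-6-R-1,2-dioxane | OC[C@@H]1CC[C@@](CO)(CCC2=C(C)C(=O)CCC2(C)C)OO1 | intermediate
20 | (3S,6R)-3-(tert-butyldimethylsilyloxymethyl)-6-hydroxymethyl-6-R-1,2-dioxane | CC(C)(C)[Si](C)(C)OC[C@@H]1CC[C@@](CO)(CCC2=C(C)C(=O)CCC2(C)C)OO1 | intermediate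
21 | triflate of 20 at the C6 hydroxymethyl group (not isolated) | CC(C)(C)[Si](C)(C)OC[C@@H]1CC[C@@](COS(=O)(=O)C(F)(F)F)(CCC2=C(C)C(=O)CCC2(C)C)OO1 | intermediate
22 | (3S,6R)-3-(tert-butyldimethylsilyloxymethyl)-6-iodomethyl-6-R-1,2-dioxane | CC(C)(C)[Si](C)(C)OC[C@@H]1CC[C@@](CI)(CCC2=C(C)C(=O)CCC2(C)C)OO1 | intermediate
23 | (3S,6R)-3-(tert-butyldimethylsilyloxymethyl)-6-methyl-6-R-1,2-dioxane | CC(C)(C)[Si](C)(C)OC[C@@H]1CC[C@@](C)(CCC2=C(C)C(=O)CCC2(C)C)OO1 | intermediate
24 | (3S,6R)-3-hydroxymethyl-6-methyl-6-R-1,2-dioxane (not isolated) | OC[C@@H]1CC[C@@](C)(CCC2=C(C)C(=O)CCC2(C)C)OO1 | intermediate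
25 | (3S,6R)-6-methyl-6-R-1,2-dioxane-3-carbaldehyde (not isolated) | O=C[C@@H]1CC[C@@](C)(CCC2=C(C)C(=O)CCC2(C)C)OO1 | intermediate
26 | (3S,6R)-6-methyl-6-R-1,2-dioxane-3-carboxylic acid | OC(=O)[C@@H]1CC[C@@](C)(CCC2=C(C)C(=O)CCC2(C)C)OO1 | intermediate
27 | N-ethyl-N-nitrosourea | CCN(N=O)C(N)=O | starting material
28 | (3S,6R)-6-methyl-6-R-1,2-dioxane-3-carbonyl chloride (not isolated) | ClC(=O)[C@@H]1CC[C@@](C)(CCC2=C(C)C(=O)CCC2(C)C)OO1 | intermediate
29 | diazoethane (ethereal solution, not isolated) | CC=[N+]=[N-] | intermediate
30 | 2-diazo-1-[(3S,6R)-6-methyl-6-R-1,2-dioxan-3-yl]propan-1-one | CC(=[N+]=[N-])C(=O)[C@@H]1CC[C@@](C)(CCC2=C(C)C(=O)CCC2(C)C)OO1 | intermediate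
31 | 2-[(3S,6R)-6-methyl-6-R-1,2-dioxan-3-yl]prop-1-en-1-one, the methylketene (not isolated) | CC(=C=O)[C@@H]1CC[C@@](C)(CCC2=C(C)C(=O)CCC2(C)C)OO1 | intermediate
32 | ketene hemiacetal, methoxy cis to the C2 methyl group, hydroxyl cis to C3 (not isolated) | CO/C(O)=C(\C)[C@@H]1CC[C@@](C)(CCC2=C(C)C(=O)CCC2(C)C)OO1 | intermediate
33 | methyl diacarnoate A, methyl (2R)-2-[(3S,6R)-6-methyl-6-R-1,2-dioxan-3-yl]propanoate | COC(=O)[C@H](C)[C@@H]1CC[C@@](C)(CCC2=C(C)C(=O)CCC2(C)C)OO1 | target

Total step count: 18 steps.
Longest linear sequence: 15 steps (steps 1–3, then 7–18; the branch through steps 4–6 is equally long).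

Steps most likely to fail

Step 18. Facial selectivity in the proton transfer to C2 may be poor or reversed, since steric and stereoelectronic preferences at C3 need not agree, and a 1,2-hydrogen shift of the carbene may compete with the rearrangement. The fallback replaces substrate control by reagent control; it sets out from 30 and returns at 33.
- The photolysis is run in toluene at −78 °C without methanol, with (R)-pantolactone and a catalytic amount of Me2NEt.
- The chiral alcohol then governs the proton transfer in the adduct of ketene 31. This is the known diastereoselective addition of α-hydroxy lactones to ketenes, with C3 taking the place of the larger ketene substituent.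
- It gives the (R)-pantolactone ester F1, from which any C2 epimer can be removed as a diastereomer.
- Acid-catalysed methanolysis (MeOH, H2SO4 cat., 40 °C), which does not enolise C2, then gives 33.

Step 15. The β-peroxyalkyl radical may collapse onto the neighbouring oxygen, opening the O–O bond before hydrogen transfer. The fallback avoids any carbon radical next to the peroxide; it sets out from 20 and returns at 23.
- Triflate 21 is made as in step 14 and treated with Bu4NBH4 in CH2Cl2–toluene (0 to 40 °C).
- This is a polar SN2 hydride displacement of the kind used to deoxygenate hindered carbohydrate triflates, and borohydride leaves dialkyl peroxides intact.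
- The C11 ketone is expected to be reduced alongside, giving the allylic alcohol F2.
- MnO2 as in step 8 returns F2 to 23.

Step 1. Discrimination between iodine and bromine in the enzyme pocket may be incomplete, which erodes enantiomeric purity and cannot be repaired later. The fallback is a kinetic resolution; it sets out from 3 of insufficient purity and returns at 3.
- The bromodiol is incubated with whole cells that express a cis-dihydrodiol dehydrogenase.
- That enzyme is chosen so that it accepts only the (1S,2S) enantiomer and aromatises it to 3-bromocatechol F3, which a basic wash removes.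
- The untouched (1R,2R)-diol 3 enters step 3.

Further compounds
F1 | step 18 | (R)-pantolactone ester of (2R)-2-[(3S,6R)-6-methyl-6-R-1,2-dioxan-3-yl]propanoic acid | CC1(C)COC(=O)[C@@H]1OC(=O)[C@H](C)[C@@H]2CC[C@@](C)(CCC3=C(C)C(=O)CCC3(C)C)OO2
F2 | step 15 | (3S,6R)-3-(tert-butyldimethylsilyloxymethyl)-6-[2-(3-hydroxy-2,6,6-trimethylcyclohex-1-en-1-yl)ethyl]-6-methyl-1,2-dioxane (both C11 epimers) | CC(C)(C)[Si](C)(C)OC[C@@H]1CC[C@@](C)(CCC2=C(C)C(O)CCC2(C)C)OO1
F3 | step 1 | 3-bromocatechol | Oc1cccc(Br)c1O
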